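# Proposed synthesis of CNP0118407.1, (2S,3S,2'S,3'S)

## The problem

The target is two 2,3-trans-2,3-diaryl-2,3-dihydrobenzofurans joined by one C–C bond. Unit 1 (O1, C2, C3, benzo ring A) carries a 4-hydroxyphenyl group on C2, a hydroxyl on C4 and an (E)-4-hydroxystyryl group on C6; its C3 is bonded to C6' of unit 2 (O1', C2', C3', benzo ring D), which carries the 2,4-dihydroxyphenyl ring F on C2', the 3,5-dihydroxyphenyl ring E on C3' and a hydroxyl on C4'. In both benzo rings the ring-fusion carbon next to the benzylic stereocentre (C3a, C3a') lies between two oxygen-bearing carbons and para to the carbon substituent, a position that electrophilic substitution of a 5-substituted resorcinol does not reach, so the C3–C3a and C3'–C3a' bonds are best present from the start as a formyl group between two ether oxygens. There are four stereocentres, (2S,3S,2'S,3'S), both rings trans. Within one ring C3 (C3') can control C2 (C2'), because closure of the ring oxygen onto a C2 benzylic cation gives the trans ring, which is also the more stable one; the two pairs are held apart by ring D and cannot influence each other, so each pair needs its absolute configuration from a catalyst. Eight phenols, an (E)-stilbene and two benzylic aryl ether bonds (C2–O1, C2'–O1') next to para- or ortho,para-oxygenated aryl groups exclude hydrogenation, strong oxidants and long exposure to strong acid, and they make the last deprotection delicate. The key step is possible because C2' and C3' (and likewise C2 and C3) are adjacent sp3 carbons that each carry exactly one simple aryl group, with the heteroatom on the carbon bearing ring F and the benzo ring on the carbon bearing ring E; this is the pattern that a 1,2-metallate shift writes across an (E)-alkenylboronate grown from the C3a' formyl carbon, boron marking the carbon that later bonds to O1'.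

## Retrosynthesis

**35 to 34.** The last cut removes seven O-methyl groups from heptamethyl ether 34, which already has the C4 hydroxyl free. Methyl ethers are chosen because they survive aryllithiums, palladium, alkaline peroxide and methanolic acid; benzyl ethers would need hydrogenolysis, which the stilbene and the benzylic C–O bonds would not tolerate. The forward reaction must cleave aryl methyl ethers without irreversible opening of C2–O1 and C2'–O1'.

**34 to 33 to 32.** The O1–C2 bond of unit 1 is cut to give the acyclic 4-methoxybenzylic alcohol 33, whose ring A oxygens are both MOM ethers. Cutting C3–C3a instead would ask for arylation between two oxygens of a resorcinol, which has the wrong regiochemistry. Forward, acid removes the MOM groups and ionises the carbinol, and the ortho phenol closes trans to the C3 substituent, so only C3 must be correct in 33. Alcohol 33 comes from boronic ester 32 by C–B to C–O exchange with retention.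

**32 to 28, 30 and 19.** Both bonds that C3 and C2 make to simple aryl groups are cut at once: C3–C6' and C2–(4-methoxyphenyl). This returns the achiral alkenylboronate 28, aryllithium 30 and the complete unit 2 as aryl triflate 19. The neighbouring cut, C3–C3a with ring A as the electrophile, would need a di-ortho-substituted aryl triflate. Stepwise carbonyl additions to a unit 2 aldehyde would give no control of C3 relative to the remote C2'/C3'. Forward, the catalyst alone must set C3, since the stereocentres of 19 are too far away to help or to hinder.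

**19 to 18 to 17 to 16.** Triflate 19 comes from phenol 18. In 18 the O1'–C2' bond is cut to alcohol 17, and 17 comes from boronic ester 16. Ring D carries one methyl and two MOM ethers: only one ortho oxygen is unmasked for ring closure, the other stays as the C4' methoxy group, and the para oxygen appears as the only free phenol, so the triflate handle needs no separate differentiation step.

**16 to 10, 14 and 12 (key disconnection).** The C3'–ring E and C2'–ring F bonds are cut together, giving (E)-alkenylboronate 10, aryllithium 14 and triflate 12. Three points of the precursor are chosen deliberately: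
- Boron carries the diolate of 2 (mac) and not pinacol, because β-substituted alkenyl pinacol boronates favour Suzuki-type coupling over the metallate shift.
- One ortho oxygen of ring D is a methyl ether, the other a MOM ether.
- The para substituent of ring D is an oxygen, so that unit 2 can later serve as the triflate of the second coupling.

**10 to 8 and 2; 8 to 5 and 7; 7 to 6; 5 to 4 to 3; 2 to 1.** The boron ligand is exchanged from pinacol (8) to the diol 2, made from diketone 1. The alkene of 8 is cut by a boron–Wittig olefination into aldehyde 5 and the lithiated diborylmethane 7. Reagent 7 is made once from diborylmethane 6 and collected as a solid, because the ring A branch needs the same reagent and one batch can serve both olefinations. Aldehyde 5 comes from 2,4,6-trihydroxybenzaldehyde 3 through 4; the hydrogen bond to the formyl group differentiates the oxygens, so no directed lithiation is needed for ring D.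

**28 to 26 to 25 to 23; 23 to 21 and 22; 21 to 20.** Ring A is prepared in the same way: ligand exchange (26 to 28), boron–Wittig olefination of aldehyde 25 with the same batch of 7, and formylation of stilbene 23 between its two MOM ethers by directed lithiation. The stilbene is cut by a Horner–Wadsworth–Emmons reaction into aldehyde 21 (from 20) and phosphonate 22. Building the stilbene first saves a late olefination on the complete skeleton.

**12 from 11; 14 from 13; 30 from 29.** The two simple aryl groups come from a commercial phenol and two commercial aryl bromides.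

## Roads not taken

**Alternative 1:** The cut goes through ring E, whose ipso–ortho bond is opened so that the ring unfolds into a diketo-dioxinone chain on C3' (A2). Forward, Et3N would enolise the dioxinone of A2, its α-carbon would add to the C3'-bound ketone, and loss of water would give ring E as the acetonide-protected β-resorcylate A1.
- Merits: metal-free, mild, and the oxygen pattern of ring E arises by itself with its two phenols differentiated.
- Weak points: it builds a benzene ring that can be bought (12 is one step from a commercial phenol). The chain of A2 must be assembled by several acylations on a hindered C3' acyl group. C3' is α to a ketone in A2. An extra carboxyl carbon must later be removed next to the acid-sensitive C2'–O1' bond. The step creates no stereocentre, so C2' and C3' would have to be set earlier by a separate asymmetric reaction, and the C6' bromide still has to be elaborated.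
- Comparison: it is milder and carries less risk in its key step, and this is a real advantage. The chosen plan sets against it that one step forms two C–C bonds and both stereocentres of unit 2, and that the same step then builds unit 1.

**Alternative 2:** The cut removes three bonds of ring D (C3a'–C7a', C4'–C5', C6'–C7'), leading to the tethered diyne A4 and the alkyne A5. Forward, Cp*RuCl(cod) would join them in a [2+2+2] cycloaddition that closes ring D and the dihydrofuran ring at once to give A3.
- Merits: very convergent; the substitution pattern of ring D is fixed by the tether; C6' arrives as a protected aldehyde; conditions are neutral, so stereocentres set beforehand survive.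
- Weak points: C4' arrives bonded to silicon and not to oxygen, and converting aryl–SiMe3 into a phenol next to the hindered C3' costs steps. A4 is an alkynyl ether of a 2,4-dimethoxybenzylic alcohol, prone to ionisation, and its two stereocentres need a separate asymmetric synthesis. Regiochemistry of alkyne insertion must be controlled. The key step sets no stereocentre.
- Comparison: for assembling ring D from acyclic pieces this road is better than anything in the chosen plan. The chosen plan answers that ring D is bought with all three oxygens in place, and that its para oxygen becomes the triflate the second coupling needs.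

**Alternative 3:** The cut opens O1–C2 of unit 1 and re-forms the C3a–C2 bond, giving the spirocyclopropyl cyclohexanedione A7. Forward, Sc(OTf)3 would open the cyclopropane bond to the 4-methoxyphenyl-bearing carbon, and a dione oxygen would close on that carbon to give the tetrahydrobenzofuranone A6 (Cloke–Wilson type ring expansion); dehydrogenation of A6 would meet the chosen route at 34.
- Merits: ring A needs no protecting groups and its C4 oxygen appears as the free phenol; C3 is carried over from the cyclopropane and C2 is set trans on ring closure; unit 1 is attached to a complete unit 2 without a second hindered palladium coupling.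
- Weak points: A7 requires an enantioselective cyclopropanation of a trans-stilbene by a cyclic acceptor–acceptor carbene, a class with poor face control, and the carbene partner carries a styryl alkene of its own. Aromatising A6 needs an oxidant that must spare the stilbene and must not dehydrogenate either dihydrofuran ring to a benzofuran, which would erase the stereocentres. Unit 2 is not addressed at all.
- Comparison: it is better in protecting-group economy at ring A. The chosen plan sets against it catalyst control of C3, no change of oxidation level at ring A, and one reaction type that serves both units.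

Key step: step 8

Remark on the chemistry: which enantiomer of the ferrocenyl bisphosphine gives (1R,2S)-16 is not assumed by analogy. It is fixed in the first run of step 8 by correlating 18 with the (2S,3S) series, and the same enantiomer is then used in step 17, because ate complexes 15 and 31 present the same local alkene and 16 and 32 have the same spatial arrangement at the new centres.

## Route

Step 1
Reactants: 1 acenaphthylene-1,2-dione
Product: 2 cis-1,2-dimethyl-1,2-dihydroacenaphthylene-1,2-diol (meso 1R,2S; the mac diol)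
Conditions: AlMe3, toluene, 0 °C → rt; aq. HCl
Reagents that add atoms: trimethylaluminium, C[Al](C)C
Why: Double 1,2-addition of methyl to the 1,2-diketone; the second methyl enters anti to the aluminium alkoxide formed in the first addition, so the two hydroxyls end up cis and the diol is meso.

Step 2
Reactants: 3 2,4,6-trihydroxybenzaldehyde
Product: 4 2-hydroxy-4,6-bis(methoxymethoxy)benzaldehyde
Conditions: MOMCl (2.1 equiv), i-Pr2NEt, CH2Cl2, 0 °C → rt
Reagents that add atoms: chloromethyl methyl ether, COCCl
Why: Williamson-type O-alkylation; after the para hydroxyl and one ortho hydroxyl have reacted, the remaining ortho hydroxyl is hydrogen-bonded to the formyl group and reacts much more slowly, which gives the bis-ether selectively.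

Step 3
Reactants: 4 2-hydroxy-4,6-bis(methoxymethoxy)benzaldehyde
Product: 5 2-methoxy-4,6-bis(methoxymethoxy)benzaldehyde
Conditions: MeI, K2CO3, DMF, 40 °C
Reagents that add atoms: iodomethane, CI
Why: O-methylation of the hydrogen-bonded phenol under more forcing Williamson conditions; this oxygen becomes the C4' methoxy group, so only the two MOM oxygens are unmasked later.

Step 4
Reactants: 6 bis(4,4,5,5-tetramethyl-1,3,2-dioxaborolan-2-yl)methane
Product: 7 lithiobis(4,4,5,5-tetramethyl-1,3,2-dioxaborolan-2-yl)methane (collected as a solid under argon; one batch serves steps 5 and 15)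
Conditions: lithium 2,2,6,6-tetramethylpiperidide (LiTMP, 1.0 equiv), THF/hexane, 0 °C; precipitate filtered and washed with hexane under argon
Reagents that add atoms: lithium 2,2,6,6-tetramethylpiperidide, [Li]N1C(C)(C)CCCC1(C)C
Why: Deprotonation of the C–H acid between two boron atoms by a hindered amide base that does not add to boron; the α,α-diboryl carbanion is stabilised by both boron atoms, and its lithium salt can be collected as a solid and stored under inert gas, so a single batch supplies both olefinations of the route.

Step 5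
Reactants: 5 2-methoxy-4,6-bis(methoxymethoxy)benzaldehyde; 7 lithiobis(4,4,5,5-tetramethyl-1,3,2-dioxaborolan-2-yl)methane
Product: 8 2-{(E)-2-[2-methoxy-4,6-bis(methoxymethoxy)phenyl]ethenyl}-4,4,5,5-tetramethyl-1,3,2-dioxaborolane
Conditions: 7 (1.2 equiv), THF, −78 °C → rt
Reagents that add atoms: none
Why: Boron–Wittig olefination: the α-diboryl carbanion adds to the aldehyde and syn elimination of a boron–oxygen unit gives the 1,2-disubstituted alkenylboronate, for which aldehydes give the (E)-isomer.

Step 6
Reactants: 8 the (E)-alkenyl pinacol boronate; 2 the mac diol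
Product: 10 (E)-2-[2-methoxy-4,6-bis(methoxymethoxy)phenyl]ethenylboronic acid cyclic ester of diol 2 (B(mac) ester), via alkenylboronic acid 9 (not isolated)
Conditions: NaIO4, NH4OAc, acetone/H2O, rt; extraction; then 2, MgSO4, CH2Cl2, rt
Reagents that add atoms: none
Why: Periodate cleaves the pinacol released by hydrolysis and drives the boronic ester to the free acid at near-neutral pH, where the MOM ethers are safe; condensation with the 1,2-diol 2 under dehydration then gives the cyclic ester with the alkene geometry untouched.

Step 7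
Reactants: 11 3,5-dimethoxyphenol
Product: 12 3,5-dimethoxyphenyl trifluoromethanesulfonate
Conditions: Tf2O, pyridine, CH2Cl2, 0 °C
Reagents that add atoms: trifluoromethanesulfonic anhydride, O=S(=O)(OS(=O)(=O)C(F)(F)F)C(F)(F)F
Why: O-sulfonylation of a phenol; standard preparation of an aryl triflate.

Step 8
Reactants: 13 1-bromo-2,4-dimethoxybenzene; 10 the ring D (E)-alkenyl B(mac) ester; 12 3,5-dimethoxyphenyl trifluoromethanesulfonate
Product: 16 (1R,2S)-1-(2,4-dimethoxyphenyl)-2-(3,5-dimethoxyphenyl)-2-[2-methoxy-4,6-bis(methoxymethoxy)phenyl]ethylboronic acid cyclic ester of diol 2, via 2,4-dimethoxyphenyllithium 14 (not isolated), via lithium borate complex 15 (not isolated)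
Conditions: 13, n-BuLi, THF, −78 °C; 10, −78 °C → rt; volatiles removed in vacuo; then Pd(OAc)2 (5 mol%), MandyPhos ligand Fe[C5H3(PAr2)(CH(NMe2)Ph)]2 (Ar = 4-MeO-3,5-Me2C6H2, one enantiomer, 6 mol%), 12, THF, 60 °C
Reagents that add atoms: none
Why: Aryllithium 14 adds to the boron of 10 to give the four-coordinate ate complex 15 (two epimers at boron, which converge), zerovalent palladium carrying the chiral bisphosphine inserts into the C–O bond of triflate 12, and the resulting cationic aryl–palladium species (divalent palladium) binds the electron-rich alkene of 15. Binding triggers a 1,2-shift of the 2,4-dimethoxyphenyl group from boron to C2' anti to palladium while palladium bonds C3', and reductive elimination from the benzylic alkyl(aryl)palladium then forms the C3'–ring E bond with retention, so that ring F and ring E are added anti across the (E)-alkene and boron stays on C2'. The closest known reaction type is the enantioselective conjunctive cross-coupling of β-substituted alkenylboron ate complexes with aryl triflates under Pd(OAc)2 and a MandyPhos ligand, in which the acenaphthoquinone-derived diol on boron shifts the balance from direct Suzuki-type transmetalation to the metallate shift; this is why 10 and not 8 is used. No ring closes in this step. C3' is set by the alkene face that the chiral palladium complex selects, and C2' follows from it through the stereospecific anti shift on the (E)-alkene, which together give (1R,2S)-16. The step needs chemoselectivity for the shift over transmetalation and over β-hydride elimination, secured by the diol on boron, the chelating ligand, the triflate leaving group and the generation of 14 by exchange with n-BuLi, which leaves no lithium halide (the 1-bromobutane formed goes with the volatiles); it also needs face selectivity at a β-aryl group with two ortho ethers, which in steric demand goes beyond the reported substrates. The methyl and MOM ethers are inert, and since the later ring closure re-forms C2' under control of C3', only the configuration at C3' has to be carried forward.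

Step 9
Reactants: 16 the (1R,2S)-boronic ester
Product: 17 (1R,2S)-1-(2,4-dimethoxyphenyl)-2-(3,5-dimethoxyphenyl)-2-[2-methoxy-4,6-bis(methoxymethoxy)phenyl]ethan-1-ol
Conditions: H2O2 (30% aq.), NaOH (3 M aq.), THF, 0 °C → rt
Reagents that add atoms: hydrogen peroxide, OO
Why: Boronate oxidation: hydroperoxide adds to boron and the alkyl group shifts from boron to oxygen with retention, so C2' keeps its configuration; the ethers are stable to alkaline peroxide.

Step 10
Reactants: 17 the (1R,2S)-alcohol
Product: 18 (2S,3S)-2-(2,4-dimethoxyphenyl)-3-(3,5-dimethoxyphenyl)-4-methoxy-2,3-dihydro-1-benzofuran-6-ol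
Conditions: HCl (1 M in MeOH), 0 → 40 °C, dilute
Reagents that add atoms: none
Why: Acid cleaves both MOM acetals and ionises the 2,4-dimethoxybenzylic alcohol (SN1 cyclodehydration); the single unmasked ortho phenol closes the five-membered ring on the C2' cation from the face away from ring E on C3', so C2' is formed trans to C3' whatever its configuration in 17. The para oxygen cannot reach C2' and is left as the only free phenol.

Step 11
Reactants: 18 the (2S,3S)-benzofuran-6-ol
Product: 19 (2S,3S)-2-(2,4-dimethoxyphenyl)-3-(3,5-dimethoxyphenyl)-4-methoxy-2,3-dihydro-1-benzofuran-6-yl trifluoromethanesulfonate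
Conditions: PhNTf2, Et3N, DMAP (cat.), CH2Cl2, rt
Reagents that add atoms: N-phenylbis(trifluoromethanesulfonimide), O=S(=O)(N(c1ccccc1)S(=O)(=O)C(F)(F)F)C(F)(F)F
Why: Mild triflyl transfer to the only free phenol; the reagent is chosen over the anhydride so that no strong acid meets the benzylic ether.

Step 12
Reactants: 20 3,5-dihydroxybenzaldehyde
Product: 21 3,5-bis(methoxymethoxy)benzaldehyde
Conditions: MOMCl, i-Pr2NEt, CH2Cl2, 0 °C → rt
Reagents that add atoms: chloromethyl methyl ether, COCCl
Why: Williamson-type protection of both phenols as MOM ethers, which later direct the lithiation and are removed in the ring-closing step.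

Step 13
Reactants: 21 3,5-bis(methoxymethoxy)benzaldehyde; 22 diethyl (4-methoxybenzyl)phosphonate
Product: 23 (E)-1-[3,5-bis(methoxymethoxy)phenyl]-2-(4-methoxyphenyl)ethene
Conditions: KOt-Bu, THF, 0 °C → rt
Reagents that add atoms: none
Why: Horner–Wadsworth–Emmons olefination; benzylphosphonate anions and aromatic aldehydes give the (E)-stilbene.

Step 14
Reactants: 23 the (E)-stilbene
Product: 25 2,6-bis(methoxymethoxy)-4-[(E)-2-(4-methoxyphenyl)ethenyl]benzaldehyde, via aryllithium 24 (not isolated)
Conditions: n-BuLi, THF, −20 → 0 °C; then DMF, 0 °C → rt; aq. NH4Cl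
Reagents that add atoms: N,N-dimethylformamide, CN(C)C=O
Why: Directed ortho-lithiation: the two MOM ethers cooperate and place lithium on the carbon between them, and formylation with DMF installs the future C3 carbon at C3a.

Step 15
Reactants: 25 the ring A aldehyde; 7 lithiobis(4,4,5,5-tetramethyl-1,3,2-dioxaborolan-2-yl)methane (from the batch of step 4)
Product: 26 2-{(E)-2-[2,6-bis(methoxymethoxy)-4-[(E)-2-(4-methoxyphenyl)ethenyl]phenyl]ethenyl}-4,4,5,5-tetramethyl-1,3,2-dioxaborolane
Conditions: 7 (1.2 equiv), THF, −78 °C → rt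
Reagents that add atoms: none
Why: Boron–Wittig olefination as in step 5, giving the (E)-alkenylboronate; the stilbene is inert to the carbanion.

Step 16
Reactants: 26 the ring A (E)-alkenyl pinacol boronate; 2 the mac diol
Product: 28 (E)-2-[2,6-bis(methoxymethoxy)-4-[(E)-2-(4-methoxyphenyl)ethenyl]phenyl]ethenylboronic acid cyclic ester of diol 2, via alkenylboronic acid 27 (not isolated)
Conditions: NaIO4, NH4OAc, acetone/H2O, rt; extraction; then 2, MgSO4, CH2Cl2, rt
Reagents that add atoms: none
Why: Boron ligand exchange as in step 6; periodate alone does not attack the alkenes.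

Step 17
Reactants: 29 1-bromo-4-methoxybenzene; 28 the ring A (E)-alkenyl B(mac) ester; 19 the unit 2 triflate
Product: 32 (1R,2S)-2-[2,6-bis(methoxymethoxy)-4-[(E)-2-(4-methoxyphenyl)ethenyl]phenyl]-2-[(2S,3S)-2-(2,4-dimethoxyphenyl)-3-(3,5-dimethoxyphenyl)-4-methoxy-2,3-dihydro-1-benzofuran-6-yl]-1-(4-methoxyphenyl)ethylboronic acid cyclic ester of diol 2, via 4-methoxyphenyllithium 30 (not isolated), via lithium borate complex 31 (not isolated)
Conditions: 29, n-BuLi, THF, −78 °C; 28, −78 °C → rt; volatiles removed in vacuo; then Pd(OAc)2 (5 mol%), MandyPhos ligand Fe[C5H3(PAr2)(CH(NMe2)Ph)]2 (same enantiomer as in step 8, 6 mol%), 19, THF, 60 °C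
Reagents that add atoms: none
Why: The same conjunctive cross-coupling as in step 8: 30 adds to the boron of 28, the cationic aryl–palladium species from 19 binds the alkene of 31, the 4-methoxyphenyl group shifts to C2 anti to palladium and reductive elimination forms the C3–C6' bond. C3 is set by the ligand-selected alkene face and C2 by the anti shift on the (E)-alkene, giving (1R,2S)-32; the stereocentres of 19 are remote from the reacting carbon and are not expected to interfere. C6' of 19 has two ortho hydrogens, so the steric demand matches step 8, and the distal stilbene, an unactivated 1,2-diaryl alkene, should be a much poorer partner for the aryl–palladium cation than the borate alkene.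

Step 18
Reactants: 32 the (1R,2S)-boronic ester
Product: 33 (1R,2S)-2-[2,6-bis(methoxymethoxy)-4-[(E)-2-(4-methoxyphenyl)ethenyl]phenyl]-2-[(2S,3S)-2-(2,4-dimethoxyphenyl)-3-(3,5-dimethoxyphenyl)-4-methoxy-2,3-dihydro-1-benzofuran-6-yl]-1-(4-methoxyphenyl)ethan-1-ol
Conditions: H2O2 (30% aq.), NaOH (3 M aq.), THF, 0 °C → rt
Reagents that add atoms: hydrogen peroxide, OO
Why: Boronate oxidation with retention as in step 9; the stilbene and the ethers are stable to alkaline peroxide.

Step 19
Reactants: 33 the (1R,2S)-alcohol
Product: 34 (2S,3S)-3-[(2S,3S)-2-(2,4-dimethoxyphenyl)-3-(3,5-dimethoxyphenyl)-4-methoxy-2,3-dihydro-1-benzofuran-6-yl]-2-(4-methoxyphenyl)-6-[(E)-2-(4-methoxyphenyl)ethenyl]-2,3-dihydro-1-benzofuran-4-ol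
Conditions: HCl (1 M in MeOH), rt → 50 °C, dilute
Reagents that add atoms: none
Why: The same acid-mediated MOM cleavage and SN1 cyclodehydration as in step 10: either of the two equivalent ring A phenols closes on the 4-methoxybenzylic cation at C2 from the face away from the unit 2 substituent on C3, giving the trans ring, and the other phenol becomes the C4 hydroxyl. Methanolic HCl of this strength is the usual reagent for MOM removal from stilbenes, and should unit 2 ionise at C2' it would re-close trans.

Step 20
Reactants: 34 the heptamethyl ether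
Product: 35 (2S,3S)-3-[(2S,3S)-2-(2,4-dihydroxyphenyl)-3-(3,5-dihydroxyphenyl)-4-hydroxy-2,3-dihydro-1-benzofuran-6-yl]-2-(4-hydroxyphenyl)-6-[(E)-2-(4-hydroxyphenyl)ethenyl]-2,3-dihydro-1-benzofuran-4-ol (the target)
Conditions: BBr3 (excess), CH2Cl2, −78 °C → rt; MeOH/H2O quench at 0 °C
Reagents that add atoms: none
Why: Lewis-acid cleavage of aryl methyl ethers by bromide attack at methyl of the boron-complexed ether, the usual end game for permethylated oligostilbenes; C3 and C3' carry no leaving group, and a reversible opening at C2 or C2' would re-close to the trans ring.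

## Compound list

1 | acenaphthylene-1,2-dione | O=C1C(=O)c2cccc3cccc1c23 | starting material
2 | cis-1,2-dimethyl-1,2-dihydroacenaphthylene-1,2-diol (meso, 1R,2S; mac diol) | C[C@@]1(O)c2cccc3cccc(c23)[C@]1(C)O | intermediate
3 | 2,4,6-trihydroxybenzaldehyde | O=Cc1c(O)cc(O)cc1O | starting material
4 | 2-hydroxy-4,6-bis(methoxymethoxy)benzaldehyde | O=Cc1c(O)cc(OCOC)cc1OCOC | intermediate
5 | 2-methoxy-4,6-bis(methoxymethoxy)benzaldehyde | O=Cc1c(OC)cc(OCOC)cc1OCOC | intermediate
6 | bis(4,4,5,5-tetramethyl-1,3,2-dioxaborolan-2-yl)methane | CC1(C)OB(CB2OC(C)(C)C(C)(C)O2)OC1(C)C | starting material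
7 | lithiobis(4,4,5,5-tetramethyl-1,3,2-dioxaborolan-2-yl)methane | [Li]C(B1OC(C)(C)C(C)(C)O1)B1OC(C)(C)C(C)(C)O1 | intermediate
8 | 2-{(E)-2-[2-methoxy-4,6-bis(methoxymethoxy)phenyl]ethenyl}-4,4,5,5-tetramethyl-1,3,2-dioxaborolane | COCOc1cc(OC)c(/C=C/B2OC(C)(C)C(C)(C)O2)c(OCOC)c1 | intermediate
9 | (E)-2-[2-methoxy-4,6-bis(methoxymethoxy)phenyl]ethenylboronic acid | COCOc1cc(OC)c(/C=C/B(O)O)c(OCOC)c1 | intermediate (not isolated)
10 | cyclic ester of 9 with diol 2 (ring D alkenyl B(mac) ester) | COCOc1cc(OC)c(/C=C/B2O[C@]3(C)c4cccc5cccc(c45)[C@]3(C)O2)c(OCOC)c1 | intermediate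
11 | 3,5-dimethoxyphenol | COc1cc(O)cc(OC)c1 | starting material
12 | 3,5-dimethoxyphenyl trifluoromethanesulfonate | COc1cc(OC)cc(OS(=O)(=O)C(F)(F)F)c1 | intermediate
13 | 1-bromo-2,4-dimethoxybenzene | COc1ccc(Br)c(OC)c1 | starting material
14 | 2,4-dimethoxyphenyllithium | [Li]c1ccc(OC)cc1OC | intermediate (not isolated)
15 | lithium (2,4-dimethoxyphenyl){(E)-2-[2-methoxy-4,6-bis(methoxymethoxy)phenyl]ethenyl}borate of diol 2 (both epimers at boron) | [Li+].COCOc1cc(OC)c(/C=C/[B-]2(c3ccc(OC)cc3OC)O[C@]3(C)c4cccc5cccc(c45)[C@]3(C)O2)c(OCOC)c1 | intermediate (not isolated)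
16 | (1R,2S)-1-(2,4-dimethoxyphenyl)-2-(3,5-dimethoxyphenyl)-2-[2-methoxy-4,6-bis(methoxymethoxy)phenyl]ethylboronic acid cyclic ester of diol 2 | B1(O[C@]2(C)c3cccc4cccc(c34)[C@]2(C)O1)[C@@H](c1ccc(OC)cc1OC)[C@H](c1c(OC)cc(OCOC)cc1OCOC)c1cc(OC)cc(OC)c1 | intermediate
17 | (1R,2S)-1-(2,4-dimethoxyphenyl)-2-(3,5-dimethoxyphenyl)-2-[2-methoxy-4,6-bis(methoxymethoxy)phenyl]ethan-1-ol | O[C@@H](c1ccc(OC)cc1OC)[C@H](c1c(OC)cc(OCOC)cc1OCOC)c1cc(OC)cc(OC)c1 | intermediate
18 | (2S,3S)-2-(2,4-dimethoxyphenyl)-3-(3,5-dimethoxyphenyl)-4-methoxy-2,3-dihydro-1-benzofuran-6-ol | Oc1cc(OC)c2c(c1)O[C@H](c1ccc(OC)cc1OC)[C@H]2c1cc(OC)cc(OC)c1 | intermediate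
19 | (2S,3S)-2-(2,4-dimethoxyphenyl)-3-(3,5-dimethoxyphenyl)-4-methoxy-2,3-dihydro-1-benzofuran-6-yl trifluoromethanesulfonate | O=S(=O)(Oc1cc(OC)c2c(c1)O[C@H](c1ccc(OC)cc1OC)[C@H]2c1cc(OC)cc(OC)c1)C(F)(F)F | intermediate
20 | 3,5-dihydroxybenzaldehyde | O=Cc1cc(O)cc(O)c1 | starting material
21 | 3,5-bis(methoxymethoxy)benzaldehyde | O=Cc1cc(OCOC)cc(OCOC)c1 | intermediate
22 | diethyl (4-methoxybenzyl)phosphonate | CCOP(=O)(Cc1ccc(OC)cc1)OCC | starting material
23 | (E)-1-[3,5-bis(methoxymethoxy)phenyl]-2-(4-methoxyphenyl)ethene | COCOc1cc(/C=C/c2ccc(OC)cc2)cc(OCOC)c1 | intermediate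
24 | {2,6-bis(methoxymethoxy)-4-[(E)-2-(4-methoxyphenyl)ethenyl]phenyl}lithium | COCOc1cc(/C=C/c2ccc(OC)cc2)cc(OCOC)c1[Li] | intermediate (not isolated)
25 | 2,6-bis(methoxymethoxy)-4-[(E)-2-(4-methoxyphenyl)ethenyl]benzaldehyde | COCOc1cc(/C=C/c2ccc(OC)cc2)cc(OCOC)c1C=O | intermediate
26 | 2-{(E)-2-[2,6-bis(methoxymethoxy)-4-[(E)-2-(4-methoxyphenyl)ethenyl]phenyl]ethenyl}-4,4,5,5-tetramethyl-1,3,2-dioxaborolane | COCOc1cc(/C=C/c2ccc(OC)cc2)cc(OCOC)c1/C=C/B1OC(C)(C)C(C)(C)O1 | intermediate
27 | (E)-2-[2,6-bis(methoxymethoxy)-4-[(E)-2-(4-methoxyphenyl)ethenyl]phenyl]ethenylboronic acid | COCOc1cc(/C=C/c2ccc(OC)cc2)cc(OCOC)c1/C=C/B(O)O | intermediate (not isolated)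
28 | cyclic ester of 27 with diol 2 (ring A alkenyl B(mac) ester) | COCOc1cc(/C=C/c2ccc(OC)cc2)cc(OCOC)c1/C=C/B1O[C@]2(C)c3cccc4cccc(c34)[C@]2(C)O1 | intermediate
29 | 1-bromo-4-methoxybenzene | COc1ccc(Br)cc1 | starting material
30 | 4-methoxyphenyllithium | [Li]c1ccc(OC)cc1 | intermediate (not isolated)
31 | lithium (4-methoxyphenyl){(E)-2-[2,6-bis(methoxymethoxy)-4-[(E)-2-(4-methoxyphenyl)ethenyl]phenyl]ethenyl}borate of diol 2 (both epimers at boron) | [Li+].COCOc1cc(/C=C/c2ccc(OC)cc2)cc(OCOC)c1/C=C/[B-]1(c2ccc(OC)cc2)O[C@]2(C)c3cccc4cccc(c34)[C@]2(C)O1 | intermediate (not isolated)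
32 | (1R,2S)-2-[2,6-bis(methoxymethoxy)-4-[(E)-2-(4-methoxyphenyl)ethenyl]phenyl]-2-[(2S,3S)-2-(2,4-dimethoxyphenyl)-3-(3,5-dimethoxyphenyl)-4-methoxy-2,3-dihydro-1-benzofuran-6-yl]-1-(4-methoxyphenyl)ethylboronic acid cyclic ester of diol 2 | B1(O[C@]2(C)c3cccc4cccc(c34)[C@]2(C)O1)[C@@H](c1ccc(OC)cc1)[C@H](c1c(OCOC)cc(/C=C/c2ccc(OC)cc2)cc1OCOC)c1cc(OC)c2c(c1)O[C@H](c1ccc(OC)cc1OC)[C@H]2c1cc(OC)cc(OC)c1 | intermediate
33 | (1R,2S)-2-[2,6-bis(methoxymethoxy)-4-[(E)-2-(4-methoxyphenyl)ethenyl]phenyl]-2-[(2S,3S)-2-(2,4-dimethoxyphenyl)-3-(3,5-dimethoxyphenyl)-4-methoxy-2,3-dihydro-1-benzofuran-6-yl]-1-(4-methoxyphenyl)ethan-1-ol | O[C@@H](c1ccc(OC)cc1)[C@H](c1c(OCOC)cc(/C=C/c2ccc(OC)cc2)cc1OCOC)c1cc(OC)c2c(c1)O[C@H](c1ccc(OC)cc1OC)[C@H]2c1cc(OC)cc(OC)c1 | intermediate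
34 | (2S,3S)-3-[(2S,3S)-2-(2,4-dimethoxyphenyl)-3-(3,5-dimethoxyphenyl)-4-methoxy-2,3-dihydro-1-benzofuran-6-yl]-2-(4-methoxyphenyl)-6-[(E)-2-(4-methoxyphenyl)ethenyl]-2,3-dihydro-1-benzofuran-4-ol | COc1ccc(/C=C/c2cc(O)c3c(c2)O[C@H](c2ccc(OC)cc2)[C@H]3c2cc(OC)c3c(c2)O[C@H](c2ccc(OC)cc2OC)[C@H]3c2cc(OC)cc(OC)c2)cc1 | intermediate
35 | (2S,3S)-3-[(2S,3S)-2-(2,4-dihydroxyphenyl)-3-(3,5-dihydroxyphenyl)-4-hydroxy-2,3-dihydro-1-benzofuran-6-yl]-2-(4-hydroxyphenyl)-6-[(E)-2-(4-hydroxyphenyl)ethenyl]-2,3-dihydro-1-benzofuran-4-ol | Oc1ccc(/C=C/c2cc(O)c3c(c2)O[C@H](c2ccc(O)cc2)[C@H]3c2cc(O)c3c(c2)O[C@H](c2ccc(O)cc2O)[C@H]3c2cc(O)cc(O)c2)cc1 | target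

## Step count and least certain steps

Total: 20 steps. Longest linear sequence: 12 steps (steps 2, 3, 5, 6, 8, 9, 10, 11, 17, 18, 19, 20, from 3 to 35). The ring A branch (steps 12 to 16) joins at step 17; steps 1, 4 and 7 supply the diol 2, the olefination reagent 7 and the triflate 12.

**Step 8 (key step).** The β-aryl group of 15 has two ortho ethers. They may slow the binding of the alkene to the aryl–palladium cation, so that direct transfer of the alkenyl or aryl group from boron to palladium (Suzuki-type coupling) or protodeboronation overtakes the metallate shift; the same crowding may erode face selectivity.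

The fallback exchanges the roles of the two C3' aryl groups, so that the hindered ring sits on palladium and not on the alkene. It sets out from 5 and returns at 18.
- Dakin oxidation of 5 (mCPBA, then K2CO3/MeOH) would give 2-methoxy-4,6-bis(methoxymethoxy)phenol F1, and triflation as in step 7 would give its trifluoromethanesulfonate F2.
- Purchased 3,5-dimethoxybenzaldehyde F3 would be taken through the boron–Wittig olefination with 7 to the (E)-alkenyl pinacol boronate F4, then through the boronic acid F5 to the B(mac) ester F6, as in steps 5 and 6.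
- Addition of 14 to F6 would give the ate complex F7. Coupling with F2 under the conditions of step 8, with the ligand enantiomer that gives 2S at the diaryl carbon, would give the (1S,2S)-boronic ester F8, since anti addition now places ring D on C3' from palladium.
- Oxidation as in step 9 would give the (1S,2S)-alcohol F9, the C1 epimer of 17. Because the ring closure of step 10 re-forms C2' under control of C3', F9 would give 18 under the conditions of step 10.

This detour trades a crowded alkene for a crowded oxidative addition, which is a different failure mode.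

**Step 17.** The triflate 19 is large and electron-rich. Slow turnover may let protodeboronation or Suzuki-type coupling of 31 dominate, and the distal stilbene of 31 may be arylated in a Heck-type side reaction.

The fallback again exchanges roles. It sets out from 19 and from 23 (through its aryllithium 24) and returns at 34.
- Heck coupling of 19 with vinylboronic acid pinacol ester (Pd(OAc)2, P(o-tol)3, Et3N) would give the unit 2 (E)-alkenyl pinacol boronate F10; ligand exchange as in step 6 would lead through the boronic acid F11 to the B(mac) ester F12.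
- Quenching 24 with iodine would give the ring A aryl iodide F13.
- Addition of 30 to F12 would give the ate complex F14. Coupling with F13 under the conditions of step 17, with NaOTf as iodide scavenger and the ligand enantiomer that gives 2S at the diaryl carbon, would give the (1S,2S)-boronic ester F15.
- Oxidation would give the (1S,2S)-alcohol F16, the C1 epimer of 33, which converges on 34 under the conditions of step 19.

**Step 10 (the same closure recurs in step 19).** The C2' cation may lose the C3' proton (E1) to give a triarylethene, or be captured by the very electron-rich ring D of a second molecule, before the ortho phenol is unmasked.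

The fallback avoids the cation by a stereospecific closure. It sets out from 16 and returns at 18.
- Methanolic HCl applied to 16 would remove the MOM groups while the C–B bond is kept, giving the bis-phenol boronic ester F17.
- Oxidation as in step 9 would give the (1R,2S)-triol F18.
- Mitsunobu closure (PPh3, DIAD, THF, 0 °C) would form O1'–C2' with inversion and give 18.

Here the anti addition of step 8, retention in the oxidation and inversion in the closure together give the trans ring; if ionisation leaks in, the outcome is still trans.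

**Step 20.** Under the long exposure to BBr3 that seven methyl ethers need, the C2–O1 and C2'–O1' bonds may open to quinone-methide-type cations that arylate another molecule, and HBr may add to the stilbene.

The fallback changes the bond-breaking logic from Lewis-acid activation of the ether oxygens to SN2 attack on the methyl carbons. It sets out from 34 and returns at 35: NaSEt (excess) in DMF at 130–150 °C would demethylate the aryl ethers as phenoxides, a pathway in which no cation can form at C2 or C2' and in which the alkene is inert. No new compound is made.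

## Further compounds

F1 | step 8 | 2-methoxy-4,6-bis(methoxymethoxy)phenol | COCOc1cc(OC)c(O)c(OCOC)c1
F2 | step 8 | 2-methoxy-4,6-bis(methoxymethoxy)phenyl trifluoromethanesulfonate | COCOc1cc(OC)c(OS(=O)(=O)C(F)(F)F)c(OCOC)c1
F3 | step 8 | 3,5-dimethoxybenzaldehyde (purchased) | COc1cc(C=O)cc(OC)c1
F4 | step 8 | 2-[(E)-2-(3,5-dimethoxyphenyl)ethenyl]-4,4,5,5-tetramethyl-1,3,2-dioxaborolane | COc1cc(/C=C/B2OC(C)(C)C(C)(C)O2)cc(OC)c1
F5 | step 8 | (E)-2-(3,5-dimethoxyphenyl)ethenylboronic acid | COc1cc(/C=C/B(O)O)cc(OC)c1
F6 | step 8 | cyclic ester of F5 with diol 2 | COc1cc(/C=C/B2O[C@]3(C)c4cccc5cccc(c45)[C@]3(C)O2)cc(OC)c1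
F7 | step 8 | lithium (2,4-dimethoxyphenyl)[(E)-2-(3,5-dimethoxyphenyl)ethenyl]borate of diol 2 | [Li+].COc1cc(/C=C/[B-]2(c3ccc(OC)cc3OC)O[C@]3(C)c4cccc5cccc(c45)[C@]3(C)O2)cc(OC)c1
F8 | step 8 | (1S,2S)-1-(2,4-dimethoxyphenyl)-2-(3,5-dimethoxyphenyl)-2-[2-methoxy-4,6-bis(methoxymethoxy)phenyl]ethylboronic acid cyclic ester of diol 2 | B1(O[C@]2(C)c3cccc4cccc(c34)[C@]2(C)O1)[C@H](c1ccc(OC)cc1OC)[C@H](c1c(OC)cc(OCOC)cc1OCOC)c1cc(OC)cc(OC)c1
F9 | step 8 | (1S,2S)-1-(2,4-dimethoxyphenyl)-2-(3,5-dimethoxyphenyl)-2-[2-methoxy-4,6-bis(methoxymethoxy)phenyl]ethan-1-ol | O[C@H](c1ccc(OC)cc1OC)[C@H](c1c(OC)cc(OCOC)cc1OCOC)c1cc(OC)cc(OC)c1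
F10 | step 17 | 2-{(E)-2-[(2S,3S)-2-(2,4-dimethoxyphenyl)-3-(3,5-dimethoxyphenyl)-4-methoxy-2,3-dihydro-1-benzofuran-6-yl]ethenyl}-4,4,5,5-tetramethyl-1,3,2-dioxaborolane | CC1(C)OB(/C=C/c2cc(OC)c3c(c2)O[C@H](c2ccc(OC)cc2OC)[C@H]3c2cc(OC)cc(OC)c2)OC1(C)C
F11 | step 17 | (E)-2-[(2S,3S)-2-(2,4-dimethoxyphenyl)-3-(3,5-dimethoxyphenyl)-4-methoxy-2,3-dihydro-1-benzofuran-6-yl]ethenylboronic acid | OB(O)/C=C/c1cc(OC)c2c(c1)O[C@H](c1ccc(OC)cc1OC)[C@H]2c1cc(OC)cc(OC)c1
F12 | step 17 | cyclic ester of F11 with diol 2 | B1(O[C@]2(C)c3cccc4cccc(c34)[C@]2(C)O1)/C=C/c1cc(OC)c2c(c1)O[C@H](c1ccc(OC)cc1OC)[C@H]2c1cc(OC)cc(OC)c1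
F13 | step 17 | 2-iodo-1,3-bis(methoxymethoxy)-5-[(E)-2-(4-methoxyphenyl)ethenyl]benzene | COCOc1cc(/C=C/c2ccc(OC)cc2)cc(OCOC)c1I
F14 | step 17 | lithium (4-methoxyphenyl){(E)-2-[(2S,3S)-2-(2,4-dimethoxyphenyl)-3-(3,5-dimethoxyphenyl)-4-methoxy-2,3-dihydro-1-benzofuran-6-yl]ethenyl}borate of diol 2 | [Li+].COc1ccc([B-]2(/C=C/c3cc(OC)c4c(c3)O[C@H](c3ccc(OC)cc3OC)[C@H]4c3cc(OC)cc(OC)c3)O[C@]3(C)c4cccc5cccc(c45)[C@]3(C)O2)cc1
F15 | step 17 | (1S,2S)-2-[2,6-bis(methoxymethoxy)-4-[(E)-2-(4-methoxyphenyl)ethenyl]phenyl]-2-[(2S,3S)-2-(2,4-dimethoxyphenyl)-3-(3,5-dimethoxyphenyl)-4-methoxy-2,3-dihydro-1-benzofuran-6-yl]-1-(4-methoxyphenyl)ethylboronic acid cyclic ester of diol 2 | B1(O[C@]2(C)c3cccc4cccc(c34)[C@]2(C)O1)[C@H](c1ccc(OC)cc1)[C@H](c1c(OCOC)cc(/C=C/c2ccc(OC)cc2)cc1OCOC)c1cc(OC)c2c(c1)O[C@H](c1ccc(OC)cc1OC)[C@H]2c1cc(OC)cc(OC)c1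
F16 | step 17 | (1S,2S)-2-[2,6-bis(methoxymethoxy)-4-[(E)-2-(4-methoxyphenyl)ethenyl]phenyl]-2-[(2S,3S)-2-(2,4-dimethoxyphenyl)-3-(3,5-dimethoxyphenyl)-4-methoxy-2,3-dihydro-1-benzofuran-6-yl]-1-(4-methoxyphenyl)ethan-1-ol | O[C@H](c1ccc(OC)cc1)[C@H](c1c(OCOC)cc(/C=C/c2ccc(OC)cc2)cc1OCOC)c1cc(OC)c2c(c1)O[C@H](c1ccc(OC)cc1OC)[C@H]2c1cc(OC)cc(OC)c1
F17 | step 10 | (1R,2S)-2-(2,4-dihydroxy-6-methoxyphenyl)-1-(2,4-dimethoxyphenyl)-2-(3,5-dimethoxyphenyl)ethylboronic acid cyclic ester of diol 2 | B1(O[C@]2(C)c3cccc4cccc(c34)[C@]2(C)O1)[C@@H](c1ccc(OC)cc1OC)[C@H](c1c(OC)cc(O)cc1O)c1cc(OC)cc(OC)c1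
F18 | step 10 | 4-[(1S,2R)-2-(2,4-dimethoxyphenyl)-1-(3,5-dimethoxyphenyl)-2-hydroxyethyl]-5-methoxybenzene-1,3-diol | O[C@@H](c1ccc(OC)cc1OC)[C@H](c1c(OC)cc(O)cc1O)c1cc(OC)cc(OC)c1
F0 | step 20 | none | none
A1 | alternative 1 | 5-[(2S,3S)-6-bromo-2-(2,4-dimethoxyphenyl)-4-methoxy-2,3-dihydro-1-benzofuran-3-yl]-7-hydroxy-2,2-dimethyl-4H-1,3-benzodioxin-4-one | Brc1cc(OC)c2c(c1)O[C@H](c1ccc(OC)cc1OC)[C@H]2c1cc(O)cc2c1C(=O)OC(C)(C)O2
A2 | alternative 1 | 6-{4-[(2S,3S)-6-bromo-2-(2,4-dimethoxyphenyl)-4-methoxy-2,3-dihydro-1-benzofuran-3-yl]-2,4-dioxobutyl}-2,2-dimethyl-4H-1,3-dioxin-4-one | Brc1cc(OC)c2c(c1)O[C@H](c1ccc(OC)cc1OC)[C@H]2C(=O)CC(=O)CC1=CC(=O)OC(C)(C)O1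
A3 | alternative 2 | [(2S,3S)-6-(diethoxymethyl)-2-(2,4-dimethoxyphenyl)-3-(3,5-dimethoxyphenyl)-2,3-dihydro-1-benzofuran-4-yl]trimethylsilane | CCOC(OCC)c1cc([Si](C)(C)C)c2c(c1)O[C@H](c1ccc(OC)cc1OC)[C@H]2c1cc(OC)cc(OC)c1
A4 | alternative 2 | [(3S,4S)-4-(2,4-dimethoxyphenyl)-3-(3,5-dimethoxyphenyl)-4-(ethynyloxy)but-1-yn-1-yl]trimethylsilane | C#CO[C@H](c1ccc(OC)cc1OC)[C@H](C#C[Si](C)(C)C)c1cc(OC)cc(OC)c1
A5 | alternative 2 | 3,3-diethoxyprop-1-yne | C#CC(OCC)OCC
A6 | alternative 3 | (2S,3S)-3-[(2S,3S)-2-(2,4-dimethoxyphenyl)-3-(3,5-dimethoxyphenyl)-4-methoxy-2,3-dihydro-1-benzofuran-6-yl]-2-(4-methoxyphenyl)-6-[(E)-2-(4-methoxyphenyl)ethenyl]-3,5,6,7-tetrahydro-1-benzofuran-4(2H)-one (C6 unassigned) | COc1ccc(/C=C/C2CC(=O)C3=C(C2)O[C@H](c2ccc(OC)cc2)[C@H]3c2cc(OC)c3c(c2)O[C@H](c2ccc(OC)cc2OC)[C@H]3c2cc(OC)cc(OC)c2)cc1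
A7 | alternative 3 | trans-2-[(2S,3S)-2-(2,4-dimethoxyphenyl)-3-(3,5-dimethoxyphenyl)-4-methoxy-2,3-dihydro-1-benzofuran-6-yl]-1-(4-methoxyphenyl)-6-[(E)-2-(4-methoxyphenyl)ethenyl]spiro[2.5]octane-4,8-dione (C6 unassigned) | COc1ccc([C@@H]2[C@@H](c4cc(OC)c5c(c4)O[C@H](c4ccc(OC)cc4OC)[C@H]5c4cc(OC)cc(OC)c4)C23C(=O)CC(/C=C/c4ccc(OC)cc4)CC3=O)cc1
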